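Remark on the chemistry: the trivial name is read as the bibenzyl drawn by the SMILES, 2,4-bis(4-hydroxybenzyl)-3-[2-(3-hydroxyphenyl)ethyl]-5-methoxyphenol. Ring A is numbered as in the bibenzyl: C1 carries the bridge Cα–Cβ to ring B, and rings C and D are the 4-hydroxyphenyl rings of the benzyl groups on C2 and C6.

## Analysis of the target

The target 20 is an open-chain bibenzyl. Ring A carries, going round, OMe on C5, H on C4, OH on C3, a 4-hydroxybenzyl group (ring C) on C2, the bridge to the 3-hydroxyphenyl ring B on C1, and a second 4-hydroxybenzyl group (ring D) on C6. There is no stereocenter, so the whole problem is one of regiochemistry on a pentasubstituted benzene. The crowded part is the run of three carbon substituents on C2, C1 and C6, and it sits between two oxygens that differ only in that one is methylated. The sensitive features are the four free phenols, the electron-rich ring A with its open position C4, and the two doubly benzylic methylenes; they argue for a neutral, reductive unmasking at the end. Substitution on a ready-made ring A is awkward, because rings B, C and D are phenols of similar reactivity and C4 is the most activated position of ring A. The plan rests on the fact that ring A, apart from the O-methyl group, has a mirror plane through C1 and C4 and splits into two three-carbon halves. With a carboxyl group added on C4, the half C2–C3–C4 is the γ-carbon, keto carbon and α-carbon of a β-keto ester, and the half C5–C6–C1, together with Cα, is the ester carbon, α-carbon, central carbon and terminal carbon of a 2,3-dienoate.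

## Retrosynthetic reasoning

**20 to 19.** The C4–H bond is traced back to a C4–carboxyl bond, giving the salicylic acid 19. An acid flanked by a hydroxyl and a methoxy group on an electron-rich ring should lose CO2 on warming, so the carboxyl is traceless. It is wanted because it completes the β-keto ester half of ring A, blocks C4, and lets one of the two ring A oxygens be told from the other.

**19 to 18.** The four O–benzyl bonds (three aryl ethers and the ester) are cut together, leading to 18. Benzyl groups stand up to the strong base of the ring synthesis, and one neutral hydrogenolysis removes them all and frees the acid.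

**18 to 17.** The O–methyl bond is cut. Resorcylate 17 has a mirror plane, so its two hydroxyls are equivalent and either one gives 18. Once one is methylated, the other stays hydrogen-bonded to the ester carbonyl, which should hold the reaction at the mono ether.

**17 to 13 and 10.** Ring A is cut at C1–C2 and at C4–C5, giving β-keto ester 13 and allenoate 10.
- These cuts divide the ring into a donor with two nucleophilic carbons (γ and α of 13) and an acceptor with two electrophilic carbons (the central allene carbon and the ester carbon of 10).
- Each half brings one of the two benzyl groups, and 10 brings the bridge and ring B, so all six ring positions are fixed by the connectivity of open-chain pieces.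
- The two halves together are at the oxidation level of the arene, so the forward union needs no oxidant; it has to add the γ-carbon to the allene, then acylate the α-carbon, then tautomerize.
- Cuts elsewhere in the ring would call for an unsymmetrical ketone enolate with no such built-in order of reactivity.

**13 to 11 and 6.** The bond between the γ-carbon and the benzylic CH2 is cut, leading to benzyl acetoacetate 11 and benzylic chloride 6. The forward step is the alkylation of a dianion at its more reactive terminus.

**10 to 7 and 4, and further back.** The double bond between the α-carbon and the central carbon of the allene is cut, giving phosphonium salt 7 (through its ylide 8) and acid chloride 4 (through its ketene 9). Salt 7 comes from ylide 5 and the same chloride 6, so both benzyl groups of the target have one source. Acid chloride 4 goes back through acid 3 and ester 2 to 3-(3-hydroxyphenyl)propanoic acid 1.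

## Alternatives that were turned down

Alternative 1: The two diarylmethane bonds, C7–ring C and C7'–ring D, are cut, leaving 3-[2-(3,5-dimethoxy-2,6-dimethylphenyl)ethyl]phenyl pivalate (A1), in which ring A is already in place.
- **Forward key step:** constant-current electrolysis of A1 at a graphite anode in (CF3)2CHOH would turn both ring A methyl groups into benzylic ethers of the solvent. Phenol (A2) with catalytic TfOH would then replace both ether groups in the same flask to give 3-{2-[2,6-bis(4-hydroxybenzyl)-3,5-dimethoxyphenyl]ethyl}phenyl pivalate (A3).
- **For it:** ring A is bought and not built, rings C and D need no protecting group, and the step count is lower. On step economy it is the stronger plan.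
- **Against it:**
  - The radical cation of ring A can lose a proton from three benzylic sites, the two methyls and the bridge carbon Cα, and nothing in A1 steers it away from Cα.
  - The second methyl must be oxidized in a molecule that already holds a labile benzylic ether.
  - The benzylic cations can attack A2 ortho as well as para, and can attack C4 of another ring A, which lies between two methoxy groups.
  - A3 still has two identical methyl ethers on ring A, so one would have to be cleaved with no handle to choose it.
- **Comparison:** the chosen route is longer, but it fixes each ring A position by connectivity and uses the C4 ester to single out one oxygen.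

Alternative 2: Ring A is cut at C6–C1 and C4–C5, as in the chosen plan, but one oxidation level lower. The pieces are dimethyl 2-[4-(benzyloxy)benzyl]malonate (A4) and (E)-3-[4-(benzyloxy)benzyl]-6-[3-(benzyloxy)phenyl]hex-3-en-2-one (A5).
- **Forward key step:** with NaOMe in MeOH, A4 would add to the β-carbon of A5 and the methyl ketone would then close onto one malonate ester. The product is methyl 1,5-bis[4-(benzyloxy)benzyl]-6-{2-[3-(benzyloxy)phenyl]ethyl}-2,4-dioxocyclohexane-1-carboxylate (A6).
- **For it:** both events are textbook enolate chemistry under thermodynamic control. Aromatization through the methyl enol ether would deliver the mono methyl ether without any need to tell two phenols apart. On these two points it is stronger than the chosen route, whose key step has no precedent and whose methylation leans on chelation.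
- **Against it:**
  - The Michael addition must join a fully substituted malonate carbon to the β-carbon of an α,β-disubstituted enone. That makes a quaternary centre next to two tertiary ones, the least favourable case for a reversible conjugate addition.
  - A5 needs a regiocontrolled aldol at the methylene of an unsymmetrical ketone.
  - A6 forms as a mixture of diastereomers.
  - Three more operations follow: loss of the quaternary ester, enol ether formation and dehydrogenation. The last is an oxidation in a molecule with two doubly benzylic methylenes and three benzyl ethers.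
- **Comparison:** the chosen route reaches the aromatic oxidation level in the ring-forming step itself, because the allene brings the unsaturation.

Alternative 3: Ring A is cut at C1–C2 only, which opens it to the linear triketone (E)-1-[3-(benzyloxy)phenyl]-4-[4-(benzyloxy)benzyl]-9-[4-(benzyloxy)phenyl]non-1-ene-3,5,7-trione (A7).
- **Forward key step:** in aqueous methanolic KOH the terminal methylene of A7 would add to the cinnamoyl carbonyl carbon. Loss of water and enolization of the other two carbonyls would give 4,6-bis[4-(benzyloxy)benzyl]-5-{(E)-2-[3-(benzyloxy)phenyl]ethenyl}benzene-1,3-diol (A8).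
- **For it:** it follows the way such rings arise in nature, and A7 should be reachable in very few steps by acylating a 1,3-diketone dianion with a cinnamate. The styryl end has no α-methylene, so only one aldol mode exists. One later hydrogenation would saturate the bridge and remove all benzyl groups. In step count it is at least the equal of the chosen route.
- **Against it:**
  - The carbon between the two saturated-chain carbonyls is the most acidic position of A7 and can add to the β-carbon of the cinnamoyl unit in a 6-endo Michael closure.
  - Enol oxygens can close to pyranones.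
  - The aldol needs the least acidic carbon of a polyenolized chain to attack a conjugated, deactivated carbonyl.
  - A8 has two equivalent hydroxyls and no neighbouring group, so the single O-methylation would be statistical.
- **Comparison:** the chosen route keeps the C4 ester as a handle for that differentiation and confines the ring closure to one donor and one acceptor. It pays with a longer sequence and an untested union.

Key step: step 7

## Route

Step 1
Reactants: 1 3-(3-hydroxyphenyl)propanoic acid
Product: 2 benzyl 3-[3-(benzyloxy)phenyl]propanoate
Conditions: BnBr (2.3 equiv), K2CO3, DMF, 60 °C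
Reagents that add atoms: benzyl bromide, BrCc1ccccc1
Why: Williamson etherification of the phenol and SN2 O-alkylation of the carboxylate occur under the same conditions, so both acidic groups are benzylated without having to tell them apart.

Step 2
Reactants: 2 benzyl 3-[3-(benzyloxy)phenyl]propanoate
Product: 3 3-[3-(benzyloxy)phenyl]propanoic acid
Conditions: NaOH, THF/MeOH/H2O, 50 °C; then 1 M HCl
Reagents that add atoms: sodium hydroxide (hydroxide oxygen), [Na+].[OH-]
Why: Saponification of an unhindered alkyl ester; the aryl benzyl ether is inert to hydroxide.

Step 3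
Reactants: 3 3-[3-(benzyloxy)phenyl]propanoic acid
Product: 4 3-[3-(benzyloxy)phenyl]propanoyl chloride
Conditions: (COCl)2, DMF (cat.), CH2Cl2, 0 °C to rt
Reagents that add atoms: oxalyl chloride, ClC(=O)C(Cl)=O
Why: Acid chloride formation through the Vilsmeier-type chloroiminium catalyst; the by-products are gases, so 4 can be used crude, and the benzyl ether is not touched.

Step 4
Reactants: 5 methyl (triphenylphosphoranylidene)acetate; 6 4-(benzyloxy)benzyl chloride
Product: 7 {3-[4-(benzyloxy)phenyl]-1-methoxy-1-oxopropan-2-yl}triphenylphosphonium chloride (racemic)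
Conditions: MeCN, 80 °C
Reagents that add atoms: none
Why: C-alkylation of a stabilized phosphorus ylide by SN2 attack on an activated benzylic chloride gives the phosphonium salt; the α-substituted salt is less acidic than the parent salt, so proton exchange with unreacted 5 should not drain the ylide.

Step 5
Reactants: 7 {3-[4-(benzyloxy)phenyl]-1-methoxy-1-oxopropan-2-yl}triphenylphosphonium chloride; 4 3-[3-(benzyloxy)phenyl]propanoyl chloride
Product: 10 methyl 2-[4-(benzyloxy)benzyl]-5-[3-(benzyloxy)phenyl]penta-2,3-dienoate (racemic), via phosphorus ylide 8 (not isolated), via ketene 9 (not isolated)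
Conditions: Et3N (2.1 equiv), CH2Cl2, 0 °C to rt, slow addition of 4
Reagents that add atoms: none
Why: Wittig olefination of a ketene made in the flask: one equivalent of Et3N frees ylide 8 from 7, the second dehydrochlorinates 4 to ketene 9, and their union with loss of Ph3PO gives the allene, the standard route to α-substituted 2,3-dienoates. The allene axis makes 10 chiral but it forms as a racemate, which is of no consequence because the axis is lost in step 7.

Step 6
Reactants: 11 benzyl acetoacetate; 6 4-(benzyloxy)benzyl chloride
Product: 13 benzyl 5-[4-(benzyloxy)phenyl]-3-oxopentanoate, via acetoacetate dianion 12 (not isolated)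
Conditions: LiN(iPr)2 (2.1 equiv), THF, −78 to 0 °C; then 6 (1 equiv), 0 °C; 1 M HCl
Reagents that add atoms: none
Why: γ-Alkylation of an acetoacetate dianion: the γ-carbanion is far more nucleophilic than the stabilized α-position, so the benzylic chloride is taken up at the terminal carbon only, and one equivalent of 6 guards against a second alkylation.

Step 7
Reactants: 13 benzyl 5-[4-(benzyloxy)phenyl]-3-oxopentanoate; 10 methyl 2-[4-(benzyloxy)benzyl]-5-[3-(benzyloxy)phenyl]penta-2,3-dienoate
Product: 17 benzyl 3,5-bis[4-(benzyloxy)benzyl]-4-{2-[3-(benzyloxy)phenyl]ethyl}-2,6-dihydroxybenzoate, via keto ester dianion 14 (not isolated), via Michael adduct 15 (not isolated), via cyclohexanedione 16 (not isolated)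
Conditions: 13 (1.1 equiv), LiN(iPr)2 (2.1 equiv per 13), THF, −78 to 0 °C; 10 (1 equiv), −78 °C; t-BuOH (1 equiv), −78 °C to rt (40 °C if needed); 1 M HCl
Reagents that add atoms: none
Why: Proposed new method: dianion 14 should add through its γ-carbon to the central sp carbon of allenoate 10 (C2–C1 bond), leaving a keto ester enolate and an ester dienolate; the closest known reaction types are conjugate additions of lithium enolates to the central carbon of 2,3-dienoates and [3+3] cyclizations of 1,3-dicarbonyl dianions or their bis(silyl enol ethers) with 1,3-dielectrophiles to salicylates. One equivalent of t-BuOH protonates the more basic dienolate to give 15 as its keto ester enolate, which turns the methyl ester back into an electrophile, and carbon C4 of that enolate then attacks it in a 6-(enolendo)-exo-trig Claisen closure (C4–C5 bond) that expels methoxide and gives 16. Compound 16 is already at the oxidation level of the arene, so proton shifts alone (alkene into the ring, two enolizations) give 17, and this aromatization makes the sequence irreversible. No stereocenter is formed that survives: the allene axis of 10, the sp3 centres of 15 and 16 and the alkene geometry are all erased, and a conjugated isomer of 15 with the wrong geometry can return through the dienolate. Regiochemistry needs γ-attack at the allene before α-attack at the ester; the γ-site is by far the most nucleophilic position of 14, and a slight excess of 14 at −78 °C is meant to outrun proton transfer from the allenic C–H of 10, which would leave the monoanion of 13 to add through C4 and end in an isomeric resorcylate. The enolate oxygen on C3 can also reach the ester through a six-membered ring, but that O-acylation to an enol lactone is reversible under the alkoxides present, while C-acylation is drained by aromatization, so warming should funnel the material to 17. The t-BuOLi and MeOLi formed are used up in deprotonating the two phenolic hydroxyls of 17, so no free methoxide should remain to exchange the benzyl ester.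

Step 8
Reactants: 17 benzyl 3,5-bis[4-(benzyloxy)benzyl]-4-{2-[3-(benzyloxy)phenyl]ethyl}-2,6-dihydroxybenzoate
Product: 18 benzyl 3,5-bis[4-(benzyloxy)benzyl]-4-{2-[3-(benzyloxy)phenyl]ethyl}-2-hydroxy-6-methoxybenzoate
Conditions: MeI (1.1 equiv), K2CO3 (1.1 equiv), acetone, 40 °C
Reagents that add atoms: iodomethane, CI
Why: Williamson O-methylation; the two hydroxyls of 17 are related by its mirror plane, so either gives 18. After the first methylation the remaining hydroxyl is held in a hydrogen bond to the ester carbonyl, which lowers its reactivity and should stop the reaction at the mono ether, as is usual for 2,6-dihydroxybenzoates.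

Step 9
Reactants: 18 benzyl 3,5-bis[4-(benzyloxy)benzyl]-4-{2-[3-(benzyloxy)phenyl]ethyl}-2-hydroxy-6-methoxybenzoate
Product: 19 2-hydroxy-3,5-bis(4-hydroxybenzyl)-4-[2-(3-hydroxyphenyl)ethyl]-6-methoxybenzoic acid
Conditions: H2 (1 atm), 10% Pd/C, EtOAc/MeOH, rt
Reagents that add atoms: none
Why: Catalytic hydrogenolysis cleaves the three aryl benzyl ethers and the benzyl ester in one operation; the aryl methyl ether, the diarylmethane C–C bonds and the bibenzyl bridge are inert under these conditions.

Step 10
Reactants: 19 2-hydroxy-3,5-bis(4-hydroxybenzyl)-4-[2-(3-hydroxyphenyl)ethyl]-6-methoxybenzoic acid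
Product: 20 2,4-bis(4-hydroxybenzyl)-3-[2-(3-hydroxyphenyl)ethyl]-5-methoxyphenol (the target)
Conditions: DMSO (degassed), 120 °C, Ar
Reagents that add atoms: none
Why: Thermal protodecarboxylation of a salicylic acid: the ortho hydroxyl allows ipso protonation through the keto tautomer, a β-keto acid in disguise, and the second ortho oxygen and the fully substituted, electron-rich ring should speed the loss of CO2. Exclusion of air protects the tetraphenol.

## Compound list

1 | 3-(3-hydroxyphenyl)propanoic acid | OC(=O)CCc1cccc(O)c1 | starting material
2 | benzyl 3-[3-(benzyloxy)phenyl]propanoate | O=C(CCc1cccc(OCc2ccccc2)c1)OCc1ccccc1 | intermediate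
3 | 3-[3-(benzyloxy)phenyl]propanoic acid | OC(=O)CCc1cccc(OCc2ccccc2)c1 | intermediate
4 | 3-[3-(benzyloxy)phenyl]propanoyl chloride | ClC(=O)CCc1cccc(OCc2ccccc2)c1 | intermediate
5 | methyl (triphenylphosphoranylidene)acetate | COC(=O)C=P(c1ccccc1)(c1ccccc1)c1ccccc1 | starting material
6 | 4-(benzyloxy)benzyl chloride | ClCc1ccc(OCc2ccccc2)cc1 | starting material
7 | {3-[4-(benzyloxy)phenyl]-1-methoxy-1-oxopropan-2-yl}triphenylphosphonium chloride (racemic) | COC(=O)C(Cc1ccc(OCc2ccccc2)cc1)[P+](c1ccccc1)(c1ccccc1)c1ccccc1.[Cl-] | intermediate
8 | methyl 3-[4-(benzyloxy)phenyl]-2-(triphenyl-λ5-phosphanylidene)propanoate | COC(=O)C(Cc1ccc(OCc2ccccc2)cc1)=P(c1ccccc1)(c1ccccc1)c1ccccc1 | intermediate (not isolated)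
9 | 3-[3-(benzyloxy)phenyl]prop-1-en-1-one (ketene) | O=C=CCc1cccc(OCc2ccccc2)c1 | intermediate (not isolated)
10 | methyl 2-[4-(benzyloxy)benzyl]-5-[3-(benzyloxy)phenyl]penta-2,3-dienoate (racemic) | COC(=O)C(Cc1ccc(OCc2ccccc2)cc1)=C=CCc1cccc(OCc2ccccc2)c1 | intermediate
11 | benzyl acetoacetate | CC(=O)CC(=O)OCc1ccccc1 | starting material
12 | dilithium 1-(benzyloxy)buta-1,3-diene-1,3-bis(olate) (dianion of 11) | [Li+].[Li+].C=C([O-])C=C([O-])OCc1ccccc1 | intermediate (not isolated)
13 | benzyl 5-[4-(benzyloxy)phenyl]-3-oxopentanoate | O=C(CC(=O)CCc1ccc(OCc2ccccc2)cc1)OCc1ccccc1 | intermediate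
14 | dilithium 1-(benzyloxy)-5-[4-(benzyloxy)phenyl]penta-1,3-diene-1,3-bis(olate) (dianion of 13) | [Li+].[Li+].[O-]C(=CC([O-])=CCc1ccc(OCc2ccccc2)cc1)OCc1ccccc1 | intermediate (not isolated)
15 | 1-benzyl 7-methyl 4,6-bis[4-(benzyloxy)benzyl]-5-{2-[3-(benzyloxy)phenyl]ethylidene}-3-oxoheptanedioate (present as its lithium enolate; mixture of stereoisomers) | COC(=O)C(Cc1ccc(OCc2ccccc2)cc1)C(=CCc1cccc(OCc2ccccc2)c1)C(Cc1ccc(OCc2ccccc2)cc1)C(=O)CC(=O)OCc1ccccc1 | intermediate (not isolated)
16 | benzyl 3,5-bis[4-(benzyloxy)benzyl]-4-{2-[3-(benzyloxy)phenyl]ethylidene}-2,6-dioxocyclohexane-1-carboxylate (mixture of stereoisomers) | O=C(OCc1ccccc1)C1C(=O)C(Cc2ccc(OCc3ccccc3)cc2)C(=CCc2cccc(OCc3ccccc3)c2)C(Cc2ccc(OCc3ccccc3)cc2)C1=O | intermediate (not isolated)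
17 | benzyl 3,5-bis[4-(benzyloxy)benzyl]-4-{2-[3-(benzyloxy)phenyl]ethyl}-2,6-dihydroxybenzoate | O=C(OCc1ccccc1)c1c(O)c(Cc2ccc(OCc3ccccc3)cc2)c(CCc2cccc(OCc3ccccc3)c2)c(Cc2ccc(OCc3ccccc3)cc2)c1O | intermediate
18 | benzyl 3,5-bis[4-(benzyloxy)benzyl]-4-{2-[3-(benzyloxy)phenyl]ethyl}-2-hydroxy-6-methoxybenzoate | COc1c(C(=O)OCc2ccccc2)c(O)c(Cc2ccc(OCc3ccccc3)cc2)c(CCc2cccc(OCc3ccccc3)c2)c1Cc1ccc(OCc2ccccc2)cc1 | intermediate
19 | 2-hydroxy-3,5-bis(4-hydroxybenzyl)-4-[2-(3-hydroxyphenyl)ethyl]-6-methoxybenzoic acid | COc1c(C(=O)O)c(O)c(Cc2ccc(O)cc2)c(CCc2cccc(O)c2)c1Cc1ccc(O)cc1 | intermediate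
20 | 2,4-bis(4-hydroxybenzyl)-3-[2-(3-hydroxyphenyl)ethyl]-5-methoxyphenol (3,3'-dihydroxy-2,6-bis(4-hydroxybenzyl)-5-methoxybibenzyl) | COc1cc(O)c(Cc2ccc(O)cc2)c(CCc2cccc(O)c2)c1Cc1ccc(O)cc1 | target

## Step count and uncertain steps

Total step count: 10. Longest linear sequence: 8 steps (1, 2, 3, 5, 7, 8, 9, 10). Step 4 and step 6 are side branches that feed steps 5 and 7.

**Step 7 (key step, bears the label "Proposed new method:").** Three things can go wrong.
- Proton transfer from the allenic C–H of 10 to the strongly basic dianion can outrun conjugate addition. The monoanion of 13 that is left would add through its α-carbon and close through the γ-carbon, giving an isomeric ring.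
- The hard γ-carbanion may attack the ester carbonyl of 10 instead of the central allene carbon. This γ-acylation would again end in a constitutional isomer after closure.
- The closure may stop at O-acylation (the enol lactone) if the alkoxide-mediated return is slow.

Compound 17 has a mirror plane and its isomers do not, so a wrong course would be easy to recognize.

The fallback uses known aromatic chemistry and gives up the ring synthesis; it sets out from 6 and comes back at 20. Commercial 3-hydroxy-5-methoxybenzaldehyde is O-benzylated (BnBr, K2CO3, DMF) to 3-(benzyloxy)-5-methoxybenzaldehyde F1. Bromination with two equivalents of N-bromosuccinimide in MeCN should go to the two positions para to the alkoxy groups and give 3-(benzyloxy)-2,6-dibromo-5-methoxybenzaldehyde F2. Commercial 3-(benzyloxy)benzyl bromide and PPh3 give [3-(benzyloxy)benzyl]triphenylphosphonium bromide F3, and its Wittig reaction with F2 (KOtBu, THF) gives 1-(benzyloxy)-2,4-dibromo-3-{2-[3-(benzyloxy)phenyl]ethenyl}-5-methoxybenzene F4 as an E/Z mixture. Chloride 6 is turned with Zn dust and LiCl in THF into [4-(benzyloxy)benzyl]zinc chloride F5, and a double Negishi coupling with F4 (Pd(OAc)2, SPhos, THF, 60 °C) gives 1-(benzyloxy)-2,4-bis[4-(benzyloxy)benzyl]-3-{2-[3-(benzyloxy)phenyl]ethenyl}-5-methoxybenzene F6. Hydrogenation over Pd/C then saturates the alkene and removes the four benzyl ethers to give 20.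

**Step 5.** Ylide 8 may be acylated at carbon by 4 before the ketene forms, ketene 9 may dimerize, and Et3N may move the allene into conjugation with ring B.

The fallback changes the way the allene is made; it sets out from 2 and 6 and comes back at 10. Ester 2 is reduced with iBu2AlH at −78 °C to 3-[3-(benzyloxy)phenyl]propanal F7. Ohira–Bestmann homologation (dimethyl (1-diazo-2-oxopropyl)phosphonate, K2CO3, MeOH) gives 1-(benzyloxy)-3-(but-3-yn-1-yl)benzene F8. Deprotonation with n-BuLi and methyl chloroformate gives methyl 5-[3-(benzyloxy)phenyl]pent-2-ynoate F9. Deprotonation of F9 at the propargylic methylene with LiN(iPr)2 (THF, −78 °C) gives the allenyl enolate, and its α-alkylation with 6 gives 10. This deconjugative α-alkylation of 2-alkynoates is a known way to α-substituted 2,3-dienoates.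

**Step 8.** Both hydroxyls are flanked by benzyl groups, so the reaction may stall, and forcing it may cause over-methylation to the dimethyl ether.

The fallback replaces selective alkylation by selective dealkylation; it sets out from 17 and comes back at 18. Excess MeI with Cs2CO3 in DMF at 50 °C gives benzyl 3,5-bis[4-(benzyloxy)benzyl]-4-{2-[3-(benzyloxy)phenyl]ethyl}-2,6-dimethoxybenzoate F10. MgI2·OEt2 in toluene at 60 °C should then cleave one methoxy group ortho to the ester carbonyl under chelation control, while the remote benzyl ethers are left alone. If the ester benzyl group is lost at the same time, this does no harm, since step 9 removes it anyway.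

**Step 10.** The decarboxylation may be slow at temperatures the tetraphenol tolerates, and prolonged heating invites oxidative degradation.

The fallback moves the loss of the carboxyl group to a protected stage; it sets out from 18 and comes back at 20. KOH in DMSO/H2O at 120 °C, followed by acidification and warming, saponifies and decarboxylates the salicylate with the benzyl ethers still in place. This is the usual alkaline end-game of alkylresorcinol syntheses, and it gives 2,4-bis[4-(benzyloxy)benzyl]-3-{2-[3-(benzyloxy)phenyl]ethyl}-5-methoxyphenol F11. Hydrogenolysis over Pd/C then gives 20.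

## Further compounds

F1 | step 7 | 3-(benzyloxy)-5-methoxybenzaldehyde | COc1cc(C=O)cc(OCc2ccccc2)c1
F2 | step 7 | 3-(benzyloxy)-2,6-dibromo-5-methoxybenzaldehyde | COc1cc(OCc2ccccc2)c(Br)c(C=O)c1Br
F3 | step 7 | [3-(benzyloxy)benzyl]triphenylphosphonium bromide | [Br-].c1ccc(cc1)[P+](Cc1cccc(OCc2ccccc2)c1)(c1ccccc1)c1ccccc1
F4 | step 7 | 1-(benzyloxy)-2,4-dibromo-3-{2-[3-(benzyloxy)phenyl]ethenyl}-5-methoxybenzene (E/Z mixture) | COc1cc(OCc2ccccc2)c(Br)c(C=Cc2cccc(OCc3ccccc3)c2)c1Br
F5 | step 7 | [4-(benzyloxy)benzyl]zinc chloride | Cl[Zn]Cc1ccc(OCc2ccccc2)cc1
F6 | step 7 | 1-(benzyloxy)-2,4-bis[4-(benzyloxy)benzyl]-3-{2-[3-(benzyloxy)phenyl]ethenyl}-5-methoxybenzene (E/Z mixture) | COc1cc(OCc2ccccc2)c(Cc2ccc(OCc3ccccc3)cc2)c(C=Cc2cccc(OCc3ccccc3)c2)c1Cc1ccc(OCc2ccccc2)cc1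
F7 | step 5 | 3-[3-(benzyloxy)phenyl]propanal | O=CCCc1cccc(OCc2ccccc2)c1
F8 | step 5 | 1-(benzyloxy)-3-(but-3-yn-1-yl)benzene | C#CCCc1cccc(OCc2ccccc2)c1
F9 | step 5 | methyl 5-[3-(benzyloxy)phenyl]pent-2-ynoate | COC(=O)C#CCCc1cccc(OCc2ccccc2)c1
F10 | step 8 | benzyl 3,5-bis[4-(benzyloxy)benzyl]-4-{2-[3-(benzyloxy)phenyl]ethyl}-2,6-dimethoxybenzoate | COc1c(C(=O)OCc2ccccc2)c(OC)c(Cc2ccc(OCc3ccccc3)cc2)c(CCc2cccc(OCc3ccccc3)c2)c1Cc1ccc(OCc2ccccc2)cc1
F11 | step 10 | 2,4-bis[4-(benzyloxy)benzyl]-3-{2-[3-(benzyloxy)phenyl]ethyl}-5-methoxyphenol | COc1cc(O)c(Cc2ccc(OCc3ccccc3)cc2)c(CCc2cccc(OCc3ccccc3)c2)c1Cc1ccc(OCc2ccccc2)cc1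
A1 | alternative 1 | 3-[2-(3,5-dimethoxy-2,6-dimethylphenyl)ethyl]phenyl pivalate | COc1cc(OC)c(C)c(CCc2cccc(OC(=O)C(C)(C)C)c2)c1C
A2 | alternative 1 | phenol | Oc1ccccc1
A3 | alternative 1 | 3-{2-[2,6-bis(4-hydroxybenzyl)-3,5-dimethoxyphenyl]ethyl}phenyl pivalate | COc1cc(OC)c(Cc2ccc(O)cc2)c(CCc2cccc(OC(=O)C(C)(C)C)c2)c1Cc1ccc(O)cc1
A4 | alternative 2 | dimethyl 2-[4-(benzyloxy)benzyl]malonate | COC(=O)C(Cc1ccc(OCc2ccccc2)cc1)C(=O)OC
A5 | alternative 2 | (E)-3-[4-(benzyloxy)benzyl]-6-[3-(benzyloxy)phenyl]hex-3-en-2-one | CC(=O)/C(Cc1ccc(OCc2ccccc2)cc1)=C/CCc1cccc(OCc2ccccc2)c1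
A6 | alternative 2 | methyl 1,5-bis[4-(benzyloxy)benzyl]-6-{2-[3-(benzyloxy)phenyl]ethyl}-2,4-dioxocyclohexane-1-carboxylate (mixture of diastereomers) | COC(=O)C1(Cc2ccc(OCc3ccccc3)cc2)C(=O)CC(=O)C(Cc2ccc(OCc3ccccc3)cc2)C1CCc1cccc(OCc2ccccc2)c1
A7 | alternative 3 | (E)-1-[3-(benzyloxy)phenyl]-4-[4-(benzyloxy)benzyl]-9-[4-(benzyloxy)phenyl]non-1-ene-3,5,7-trione | O=C(/C=C/c1cccc(OCc2ccccc2)c1)C(Cc1ccc(OCc2ccccc2)cc1)C(=O)CC(=O)CCc1ccc(OCc2ccccc2)cc1
A8 | alternative 3 | 4,6-bis[4-(benzyloxy)benzyl]-5-{(E)-2-[3-(benzyloxy)phenyl]ethenyl}benzene-1,3-diol | Oc1cc(O)c(Cc2ccc(OCc3ccccc3)cc2)c(/C=C/c2cccc(OCc3ccccc3)c2)c1Cc1ccc(OCc2ccccc2)cc1
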